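## The problem

Wailupemycin F (31) is a 3,4-dihydronaphthalen-1(2H)-one. Its benzene ring A (C4a, C5–C8, C8a) carries five different substituents and keeps only C7 as C–H. The C8 phenol is peri to the C1 ketone, a phenyl group sits on C6, and a 4-hydroxy-2-pyron-6-yl group sits on C5, wedged between that phenyl group and the ring-B methylene C4. Ring B holds the only stereocentre, the S-configured carbinol C3. No second stereocentre exists to relay its configuration, so it has to come from a reagent, a catalyst or a resolution. C3 stands beta to the C1 ketone: loss of its oxygen across C2–C3 gives, after tautomerisation, a 1-naphthol. Once ring B is closed, base, strong acid and prolonged heat must therefore be kept away from a C1 ketone, and the C3 oxygen must never reach the ketone level. The hydroxypyrone is acidic and C-nucleophilic, and a carbonyl group on C5 is a 2,6-disubstituted benzoyl, so pyrone construction by acyl substitution at that carbon is unattractive. The enabling feature is that C8a bears the acyl carbon C1 and its neighbour C4a bears the methylene carbon C4. This is the pair of groups that an aryne C8a≡C4a takes up from the acyl–CH2 bond of a beta-keto ester, and the C8 oxygen next to C8a makes the two aryne carbons electronically different.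

## Retrosynthesis

**Protecting groups (31 ⇐ 30 ⇐ 29).** The last cuts are O–Si at C3 and O–CH3 at C8. The C3 oxygen stays a tert-butyldimethylsilyl ether from just after its creation to the final step, so the carbinol cannot be oxidised or ionised. The C8 methyl ether is the group that steers the aryne step, and its peri position to C1=O allows chelation-assisted cleavage at low temperature. The methyl group is removed first (29 to 30) while C3 is still silylated; buffered fluoride then frees the carbinol under non-basic conditions.

**Pyrone (29 ⇐ 27 ⇐ 26 ⇐ 23 + 24).** The pyrone is cut at its lactone C–O bond and at the bond between pyrone C5 and C6. Thermolysis of the beta-keto dioxinone 27 expels acetone; the acylketene 28 is trapped by the enol oxygen of the aryl ketone. 27 comes from oxidation of carbinol 26, the adduct of aldehyde 23 and the dienolate of commercial dioxinone 24. This is preferred to a Claisen acylation of a C5 ester, because addition to a di-ortho-substituted aldehyde is feasible where substitution at a 2,6-disubstituted benzoate is not. Cross-coupling of a preformed halopyrone was set aside for want of precedent.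

**C5 carbon (23 ⇐ 21 ⇐ 20).** The C5–CHO bond is cut back to an aryl bromide, formylated by bromine–lithium exchange and DMF. Organolithium chemistry requires that no ketone be present, so C1 is carried as a carbinol (21) through steps 12 and 13. This costs one reduction only, because the oxidation that makes the pyrone-arm ketone in step 14 restores C1=O at the same time. Palladium-catalysed carbonylation of the bromide would expose the beta-silyloxy ketone 20 to amine base and heat.

**Ring B (20 ⇐ 19 ⇐ 17 ⇐ 16 ⇐ 15).** C2–C3 is the one ring-B bond the aryne step leaves open, and closing it by an aldol-type reaction creates C3. A Dieckmann closure of 15 is ruled out: it gives a naphthalene-1,3-diol and erases C3. In a free keto aldehyde the arylacetaldehyde would enolise first. The donor is therefore fixed beforehand as the silyl enol ether of the methyl ketone (16), and the ester is then reduced to the aldehyde (17). The forward reaction is a Lewis-acid-mediated Mukaiyama aldol cyclisation in which a chiral boron Lewis acid must select the aldehyde face. This is the one step without direct precedent.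

**Bromide (15 ⇐ 14).** The C5–Br bond is made by electrophilic substitution para to the methoxy group, directly after the key step, when no sensitive group is present.

**Key disconnection (14 ⇐ 10 + 11).** C8a–C1 and C4a–C4 are cut together. Aryne 12, released from silyl triflate 10, inserts into the acyl–CH2 bond of methyl acetoacetate 11. This replaces a pentasubstituted keto ester by a trisubstituted benzene and a commodity chemical. It delivers the two arms at the ketone and ester levels, and asks only that the nucleophile enter at C4a.

**Aryne precursor (10 ⇐ 8 ⇐ 4 ⇐ 3 ⇐ 1 + 2).** The triflate oxygen of 10 is the phenol oxygen of 3. The silyl group enters by carbamate-directed lithiation at the position between the two oxygens (4 to 8). Biaryl 3 is one Suzuki–Miyaura coupling away from commercial 1 and 2.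

## Roads not taken

**Alternative 1: gold-catalysed furan-yne cyclisation to the phenol.** The cut runs through ring A. Ph3PAuNTf2 (monovalent gold) activates the alkyne of 2-[(2R,4S)-2,4-bis(tert-butyldimethylsilyloxy)hex-5-yn-1-yl]-3-(tert-butyldimethylsilyloxymethyl)-4-phenylfuran A1. C4a–C8a and C7–C8 are formed, the furan oxygen ends on C8, and the cis-1,3-bis(silyloxy)tetralin-8-ol A2 results.
- Merits: one step builds ring A and closes ring B. The C8 phenol is placed by the mechanism and needs no protection. C1 is at the carbinol level, so ring B cannot aromatise. C3 is brought in from an acyclic 1,3-diol array, for which reliable asymmetric methods exist. In stereocontrol this road is better than the chosen plan.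
- Weak points: A1 is a 2,3,4-trisubstituted furan with a six-carbon chain and two stereocentres, one of which (C1) is made only to be oxidised away. A propargylic silyl ether sits next to the gold-activated alkyne. An all-carbon tether closing a six-membered ring, with substituents on furan C3 and C4, is the less favourable case for this cyclisation. The three silyl ethers of A2 must be told apart, and the pyrone still has to be grown from the CH2O group by the aldehyde chemistry of steps 13 to 15.
- Comparison: the chosen plan sets against the safer stereochemistry a five-step, precedent-controlled entry to the substituted ring from a commercial bromophenol, and accepts one unprecedented enantioselective closure with a resolution behind it.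

**Alternative 2: toluate Michael–Dieckmann annulation onto a chiral dioxinone.** C4–C3 and C2–C1 are cut. The benzylic anion of methyl 3-(1,3-dioxolan-2-yl)-6-methoxy-2-methyl-4-phenylbenzoate A3 adds to carbon 6 of (R)-2-tert-butyl-4H-1,3-dioxin-4-one A4. The resulting enolate is acylated by the aryl ester and gives the tricyclic enol A5.
- Merits: ring B and C3 arise in one convergent step, and the acetal centre of A4 controls C3 by substrate control. In setting C3 this road is at least as good as the chosen one.
- Weak points: the whole substitution problem of ring A is moved into A3, a hexasubstituted benzene whose lateral lithiation must compete with the flanking acetal and ester. A5 still carries the lactone carbon on C2. Its removal means opening the acetal and decarboxylating a beta-keto acid whose C3 oxygen is beta to an enolised carbonyl. These are the conditions under which such annulation products normally aromatise to naphthols.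
- Comparison: the chosen plan never has a carboxyl group on C2 and keeps the C3 oxygen silylated whenever C1 is a ketone.

**Alternative 3: desymmetrising benzannulation of dihydrophloroglucinol.** C5–C4a is cut. In methyl (E)-5-[4-(tert-butyldimethylsilyloxy)-2,6-dioxocyclohexyl]-5-oxo-3-phenylpent-3-enoate A6, the glutaconate CH2 condenses with one of the two enantiotopic ring carbonyls under a chiral phosphoric acid such as 3,3'-bis(2,4,6-triisopropylphenyl)-1,1'-binaphthyl-2,2'-diyl hydrogen phosphate, of the enantiomeric series that gives 3S. Loss of water aromatises ring A to the tetralone ester A7.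
- Merits: this is the shortest road. Ring B comes from a cheap dione, C3 from a desymmetrisation in the ring-forming step, and A7 already has the free C8 phenol, the C1 ketone and the C5 carboxyl carbon. In step economy it is clearly better than the chosen plan.
- Weak points: the acid catalyst must tell apart two carbonyls of a fully enolised 2-acyl-1,3-dione whose tautomerism exchanges them, with the prostereogenic carbon remote from the reacting centre. The 5-silyloxy dione can lose silanol under acid and turn ring B into a resorcinol. The C5 ester of A7 is a 2,6-disubstituted benzoate, so the pyrone would still need a detour through the aldehyde.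
- Comparison: the chosen plan is longer, but it rests its ring construction on a documented aryne reaction and confines its one unprecedented demand to a step that has a workable fallback.

Key step: step 5

Assumption: the (S)-tryptophan-derived oxazaborolidinone of step 9 is taken to expose the re face of the bound aldehyde to the tethered enol silane, which gives 3S. If the opposite sense is found, the catalyst from (R)-tryptophan is used and nothing else changes.

Step 1
Reactants: 1 3-bromo-5-methoxyphenol; 2 phenylboronic acid
Product: 3 3-methoxy-5-phenylphenol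
Conditions: Pd(PPh3)4 (3 mol%), K2CO3 (3 equiv), 1,4-dioxane/H2O 4:1, 90 °C
Reagents that add atoms: none
Why: Suzuki–Miyaura coupling; zerovalent palladium inserts into the C–Br bond and the free phenol is tolerated as its phenoxide in aqueous carbonate, so the biaryl forms without a protecting group.

Step 2
Reactants: 3 3-methoxy-5-phenylphenol
Product: 4 3-methoxy-5-phenylphenyl N-isopropylcarbamate
Conditions: i-PrNCO (1.5 equiv), Et3N (0.2 equiv), CH2Cl2, rt
Reagents that add atoms: isopropyl isocyanate, CC(C)N=C=O
Why: Amine-catalysed carbamoylation of a phenol by an isocyanate; the secondary carbamate directs ortho-lithiation strongly once its N–H is silylated and can later be taken off by mild base.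

Step 3
Reactants: 4 3-methoxy-5-phenylphenyl N-isopropylcarbamate
Product: 8 3-methoxy-5-phenyl-2-(trimethylsilyl)phenyl N-isopropylcarbamate, via N-silyl carbamate 5 (not isolated), via aryllithium 6 (not isolated), via bis-silyl carbamate 7 (not isolated)
Conditions: t-BuMe2SiOTf (1.1 equiv), TMEDA (1.1 equiv), Et2O, 0 °C to rt; n-BuLi (2 equiv), TMEDA (2 equiv), −78 °C; Me3SiCl (3 equiv), −78 °C to rt; 2 M HCl
Reagents that add atoms: chlorotrimethylsilane, C[Si](C)(C)Cl
Why: Directed ortho-metalation; N-silylation masks the acidic N–H, n-BuLi/TMEDA then removes the proton between the carbamate and methoxy oxygens, where both groups cooperate (the other ortho site has one director only), Me3SiCl traps the anion at −78 °C before a carbamoyl shift can occur, and aqueous acid removes the N-silyl group.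

Step 4
Reactants: 8 3-methoxy-5-phenyl-2-(trimethylsilyl)phenyl N-isopropylcarbamate
Product: 10 3-methoxy-5-phenyl-2-(trimethylsilyl)phenyl trifluoromethanesulfonate, via silyl phenol 9 (not isolated)
Conditions: Et2NH (1.5 equiv), DBU (1.5 equiv), MeCN, 40 °C; then PhNTf2 (1.5 equiv), rt
Reagents that add atoms: N-phenylbis(trifluoromethanesulfonimide), O=S(=O)(N(c1ccccc1)S(=O)(=O)C(F)(F)F)C(F)(F)F
Why: Base-induced carbamate cleavage by loss of isocyanate (elimination after N-deprotonation, the isocyanate being scavenged by Et2NH) followed by triflation of the phenoxide in the same flask, which avoids handling the protodesilylation-prone ortho-silyl phenol.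

Step 5
Reactants: 10 3-methoxy-5-phenyl-2-(trimethylsilyl)phenyl trifluoromethanesulfonate; 11 methyl acetoacetate
Product: 14 methyl 2-(2-acetyl-3-methoxy-5-phenylphenyl)acetate, via aryne 12 (not isolated), via cyclobutenoxide 13 (not isolated)
Conditions: 10 (1.25 equiv), 11 (1.0 equiv), CsF (2.5 equiv), MeCN (0.2 M), 80 °C
Reagents that add atoms: none
Why: Fluoride removes the trimethylsilyl group of 10 and triflate leaves, giving aryne 12 with the triple bond between C8a and C4a. Deprotonated 11 adds through carbon to C4a, the charge that develops at C8a closes onto the ketone carbonyl to give benzocyclobutenoxide 13, and 13 fragments to the aryl ketone and an ester-stabilised carbanion that is protonated to 14. The closest known reaction type is the acyl-alkylation of arynes by beta-keto esters (formal insertion into the acyl–CH2 sigma bond), documented for 3-methoxybenzyne with the acyl group ending beside the methoxy group. No ring is closed and no stereocentre is formed; the step makes C8a–C1 and C4a–C4 and lays both arms of ring B on neighbouring carbons at the ketone and ester oxidation levels. The selectivity needed is regiochemical: the nucleophile must enter at C4a. The C8 methoxy group secures it, since its inductive effect distorts the aryne and stabilises charge at C8a, while C5 next to C4a is unsubstituted and the C6 phenyl group is meta to the site of attack. C- over O-arylation follows from the soft carbon terminus of the enolate in MeCN, and running 11 as the limiting partner against a small excess of 10 keeps a second arylation of the acidic CH2 of 14 low.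

Step 6
Reactants: 14 methyl 2-(2-acetyl-3-methoxy-5-phenylphenyl)acetate
Product: 15 methyl 2-(2-acetyl-6-bromo-3-methoxy-5-phenylphenyl)acetate
Conditions: NBS (1.05 equiv), MeCN, 0 °C to rt
Reagents that add atoms: N-bromosuccinimide, O=C1CCC(=O)N1Br
Why: Electrophilic aromatic bromination; the methoxy group directs para to C5, the acetyl group (twisted out of the ring plane by its two ortho neighbours) is meta to both free positions and does not discriminate, and without added acid the ketone methyl group and the pendant phenyl ring should not compete.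

Step 7
Reactants: 15 methyl 2-(2-acetyl-6-bromo-3-methoxy-5-phenylphenyl)acetate
Product: 16 methyl 2-{6-bromo-3-methoxy-5-phenyl-2-[1-(trimethylsilyloxy)ethenyl]phenyl}acetate
Conditions: Me3SiOTf (1.2 equiv), Et3N (1.6 equiv), CH2Cl2, 0 °C
Reagents that add atoms: trimethylsilyl trifluoromethanesulfonate, C[Si](C)(C)OS(=O)(=O)C(F)(F)F
Why: Soft enolisation of a methyl ketone to its silyl enol ether; the ketone reacts faster than the ester under silyl triflate and amine, only one enol regiochemistry is possible, and any ketene silyl acetal formed from the ester reverts on work-up.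

Step 8
Reactants: 16 methyl 2-{6-bromo-3-methoxy-5-phenyl-2-[1-(trimethylsilyloxy)ethenyl]phenyl}acetate
Product: 17 2-{6-bromo-3-methoxy-5-phenyl-2-[1-(trimethylsilyloxy)ethenyl]phenyl}acetaldehyde
Conditions: i-Bu2AlH (1.1 equiv), CH2Cl2, −78 °C; MeOH, then aq. potassium sodium tartrate (KNaC4H4O6)
Reagents that add atoms: none
Why: Partial reduction of a methyl ester to the aldehyde at −78 °C, where the reduction stops at the aldehyde oxidation level until quench; the silyl enol ether and the aryl bromide are inert to the hydride, and the aldehyde is used at once without chromatography.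

Step 9
Reactants: 17 2-{6-bromo-3-methoxy-5-phenyl-2-[1-(trimethylsilyloxy)ethenyl]phenyl}acetaldehyde
Product: 19 (S)-5-bromo-3-hydroxy-8-methoxy-6-phenyl-3,4-dihydronaphthalen-1(2H)-one, via trimethylsilyl ether 18 (not isolated)
Conditions: (S)-2-butyl-4-(1H-indol-3-ylmethyl)-3-(4-methylbenzenesulfonyl)-1,3,2-oxazaborolidin-5-one (0.4 equiv, from N-tosyl-(S)-tryptophan and BuB(OH)2), EtCN, −78 °C, slow addition of 17; then 1 M HCl, THF, 0 °C
Reagents that add atoms: none
Why: Proposed new method: the boron Lewis acid binds the aldehyde oxygen of 17 and the tethered silyl enol ether attacks C3 through an open transition state in a 6-(enolendo)-exo-trig closure that forms C2–C3; the indolylmethyl group of the catalyst covers one face of the bound formyl group, so C2 is expected to add to the re face, which is 3S; silyl transfer gives 18 and dilute acid frees 19. The closest known reaction types are the enantioselective intermolecular Mukaiyama aldol addition of acetophenone silyl enol ethers to aliphatic aldehydes under N-sulfonylamino-acid oxazaborolidinone catalysis and the racemic Lewis-acid-promoted intramolecular Mukaiyama aldol cyclisation. Slow addition of 17 is meant to keep the racemic, silyl-cation-carried pathway low.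

Step 10
Reactants: 19 (S)-5-bromo-3-hydroxy-8-methoxy-6-phenyl-3,4-dihydronaphthalen-1(2H)-one
Product: 20 (S)-5-bromo-3-(tert-butyldimethylsilyloxy)-8-methoxy-6-phenyl-3,4-dihydronaphthalen-1(2H)-one
Conditions: t-BuMe2SiOTf (1.2 equiv), 2,6-lutidine (2.0 equiv), CH2Cl2, −78 °C
Reagents that add atoms: tert-butyldimethylsilyl trifluoromethanesulfonate, CC(C)(C)[Si](C)(C)OS(=O)(=O)C(F)(F)F
Why: Silylation of a secondary alcohol with silyl triflate and a hindered weak base at low temperature, conditions under which a beta-hydroxy ketone should neither eliminate nor undergo retro-aldol cleavage; the configuration at C3 is untouched.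

Step 11
Reactants: 20 (S)-5-bromo-3-(tert-butyldimethylsilyloxy)-8-methoxy-6-phenyl-3,4-dihydronaphthalen-1(2H)-one
Product: 21 (3S)-5-bromo-3-(tert-butyldimethylsilyloxy)-8-methoxy-6-phenyl-1,2,3,4-tetrahydronaphthalen-1-ol (both C1 epimers)
Conditions: NaBH4 (1.5 equiv), CeCl3·7H2O (1.0 equiv), MeOH, 0 °C
Reagents that add atoms: none
Why: Luche-type carbonyl reduction; the ketone is removed before organolithium chemistry, and the configuration of the new C1 carbinol is irrelevant because step 14 oxidises it back.

Step 12
Reactants: 21 (3S)-5-bromo-3-(tert-butyldimethylsilyloxy)-8-methoxy-6-phenyl-1,2,3,4-tetrahydronaphthalen-1-ol (both C1 epimers)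
Product: 23 (3S)-3-(tert-butyldimethylsilyloxy)-1-hydroxy-8-methoxy-6-phenyl-1,2,3,4-tetrahydronaphthalene-5-carbaldehyde (tetralone numbering kept; both C1 epimers), via dilithio alkoxide 22 (not isolated)
Conditions: t-BuLi (3.2 equiv), THF, −78 °C; DMF (5 equiv), −78 to 0 °C; aq. NH4Cl
Reagents that add atoms: N,N-dimethylformamide, CN(C)C=O
Why: Bromine–lithium exchange followed by formylation with DMF; the first equivalent of t-BuLi deprotonates the carbinol, exchange at −78 °C is faster than any ortho-lithiation next to the methoxy group, and a lithium alkoxide at this temperature should not move the silyl group from O3 to O1.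

Step 13
Reactants: 23 (3S)-3-(tert-butyldimethylsilyloxy)-1-hydroxy-8-methoxy-6-phenyl-1,2,3,4-tetrahydronaphthalene-5-carbaldehyde (tetralone numbering kept; both C1 epimers); 24 2,2,6-trimethyl-4H-1,3-dioxin-4-one
Product: 26 6-{2-hydroxy-2-[(3S)-3-(tert-butyldimethylsilyloxy)-1-hydroxy-8-methoxy-6-phenyl-1,2,3,4-tetrahydronaphthalen-5-yl]ethyl}-2,2-dimethyl-4H-1,3-dioxin-4-one (mixture of carbinol epimers), via lithium dienolate 25 (not isolated)
Conditions: 24 (3.0 equiv), LiN(i-Pr)2 (3.0 equiv), THF, −78 °C; then 23, −78 to −40 °C; aq. NH4Cl
Reagents that add atoms: none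
Why: Vinylogous aldol addition; the lithium dienolate of the dioxinone reacts with aldehydes at its exocyclic gamma carbon, an aldehyde accepts a nucleophile even between two ortho substituents, and the new carbinol centre need not be controlled since step 14 oxidises it.

Step 14
Reactants: 26 6-{2-hydroxy-2-[(3S)-3-(tert-butyldimethylsilyloxy)-1-hydroxy-8-methoxy-6-phenyl-1,2,3,4-tetrahydronaphthalen-5-yl]ethyl}-2,2-dimethyl-4H-1,3-dioxin-4-one (mixture of carbinol epimers)
Product: 27 (S)-6-{2-[3-(tert-butyldimethylsilyloxy)-8-methoxy-1-oxo-6-phenyl-1,2,3,4-tetrahydronaphthalen-5-yl]-2-oxoethyl}-2,2-dimethyl-4H-1,3-dioxin-4-one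
Conditions: Dess–Martin periodinane (3.0 equiv), NaHCO3 (6 equiv), CH2Cl2, 0 °C to rt
Reagents that add atoms: none
Why: Dess–Martin oxidation of both benzylic carbinols in one operation, which merges all epimers into a single compound and restores C1=O; the buffered, non-basic medium spares the beta-silyloxy ketone and the silyl ether keeps C3 from being oxidised.

Step 15
Reactants: 27 (S)-6-{2-[3-(tert-butyldimethylsilyloxy)-8-methoxy-1-oxo-6-phenyl-1,2,3,4-tetrahydronaphthalen-5-yl]-2-oxoethyl}-2,2-dimethyl-4H-1,3-dioxin-4-one
Product: 29 (S)-3-(tert-butyldimethylsilyloxy)-5-(4-hydroxy-2-oxo-2H-pyran-6-yl)-8-methoxy-6-phenyl-3,4-dihydronaphthalen-1(2H)-one, via acylketene 28 (not isolated)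
Conditions: toluene (0.01 M), 110 °C
Reagents that add atoms: none
Why: Thermal retro-hetero-Diels–Alder loss of acetone from the dioxinone gives acylketene 28, which is captured by the enol oxygen of the neighbouring aryl ketone in a six-membered lactonisation to the 4-hydroxy-2-pyrone; the medium is neutral, and dilution and a short heating time limit exposure of the beta-silyloxy ketone.

Step 16
Reactants: 29 (S)-3-(tert-butyldimethylsilyloxy)-5-(4-hydroxy-2-oxo-2H-pyran-6-yl)-8-methoxy-6-phenyl-3,4-dihydronaphthalen-1(2H)-one
Product: 30 (S)-3-(tert-butyldimethylsilyloxy)-8-hydroxy-5-(4-hydroxy-2-oxo-2H-pyran-6-yl)-6-phenyl-3,4-dihydronaphthalen-1(2H)-one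
Conditions: BCl3 (3.0 equiv, 1 M in CH2Cl2), CH2Cl2, −78 to −30 °C; aq. NaHCO3
Reagents that add atoms: none
Why: Chelation-assisted cleavage of an aryl methyl ether peri to a carbonyl group; boron bridges the C1 carbonyl and the C8 oxygen, so the methyl group is lost at low temperature, while the secondary silyl ether at C3 reacts more slowly and keeps the carbinol from binding boron.

Step 17
Reactants: 30 (S)-3-(tert-butyldimethylsilyloxy)-8-hydroxy-5-(4-hydroxy-2-oxo-2H-pyran-6-yl)-6-phenyl-3,4-dihydronaphthalen-1(2H)-one
Product: 31 wailupemycin F
Conditions: HF·pyridine, pyridine, THF, 0 °C to rt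
Reagents that add atoms: none
Why: Fluoride-mediated desilylation in a buffered, weakly acidic medium; no base is present, so neither retro-aldol cleavage nor dehydration of the freed beta-hydroxy ketone should occur, and the S configuration set in step 9 is carried into the target.

## Compound list

1 | 3-bromo-5-methoxyphenol | COc1cc(O)cc(Br)c1 | starting material
2 | phenylboronic acid | OB(O)c1ccccc1 | starting material
3 | 3-methoxy-5-phenylphenol | COc1cc(O)cc(-c2ccccc2)c1 | intermediate
4 | 3-methoxy-5-phenylphenyl N-isopropylcarbamate | COc1cc(OC(=O)NC(C)C)cc(-c2ccccc2)c1 | intermediate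
5 | 3-methoxy-5-phenylphenyl N-(tert-butyldimethylsilyl)-N-isopropylcarbamate (not isolated) | COc1cc(OC(=O)N(C(C)C)[Si](C)(C)C(C)(C)C)cc(-c2ccccc2)c1 | intermediate
6 | {2-[N-(tert-butyldimethylsilyl)-N-isopropylcarbamoyloxy]-6-methoxy-4-phenylphenyl}lithium (not isolated) | [Li]c1c(OC)cc(-c2ccccc2)cc1OC(=O)N(C(C)C)[Si](C)(C)C(C)(C)C | intermediate
7 | 3-methoxy-5-phenyl-2-(trimethylsilyl)phenyl N-(tert-butyldimethylsilyl)-N-isopropylcarbamate (not isolated) | COc1cc(-c2ccccc2)cc(OC(=O)N(C(C)C)[Si](C)(C)C(C)(C)C)c1[Si](C)(C)C | intermediate
8 | 3-methoxy-5-phenyl-2-(trimethylsilyl)phenyl N-isopropylcarbamate | COc1cc(-c2ccccc2)cc(OC(=O)NC(C)C)c1[Si](C)(C)C | intermediate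
9 | 3-methoxy-5-phenyl-2-(trimethylsilyl)phenol (not isolated) | COc1cc(-c2ccccc2)cc(O)c1[Si](C)(C)C | intermediate
10 | 3-methoxy-5-phenyl-2-(trimethylsilyl)phenyl trifluoromethanesulfonate | COc1cc(-c2ccccc2)cc(OS(=O)(=O)C(F)(F)F)c1[Si](C)(C)C | intermediate
11 | methyl acetoacetate | COC(=O)CC(C)=O | starting material
12 | 3-methoxy-5-phenylbenzyne (not isolated) | COC1=CC(c2ccccc2)=CC#C1 | intermediate
13 | cesium 8-(methoxycarbonyl)-5-methoxy-7-methyl-3-phenylbicyclo[4.2.0]octa-1,3,5-trien-7-olate (not isolated) | COC(=O)C1c2cc(-c3ccccc3)cc(OC)c2C1(C)[O-].[Cs+] | intermediate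
14 | methyl 2-(2-acetyl-3-methoxy-5-phenylphenyl)acetate | COC(=O)Cc1cc(-c2ccccc2)cc(OC)c1C(C)=O | intermediate
15 | methyl 2-(2-acetyl-6-bromo-3-methoxy-5-phenylphenyl)acetate | COC(=O)Cc1c(Br)c(-c2ccccc2)cc(OC)c1C(C)=O | intermediate
16 | methyl 2-{6-bromo-3-methoxy-5-phenyl-2-[1-(trimethylsilyloxy)ethenyl]phenyl}acetate | COC(=O)Cc1c(Br)c(-c2ccccc2)cc(OC)c1C(=C)O[Si](C)(C)C | intermediate
17 | 2-{6-bromo-3-methoxy-5-phenyl-2-[1-(trimethylsilyloxy)ethenyl]phenyl}acetaldehyde | O=CCc1c(Br)c(-c2ccccc2)cc(OC)c1C(=C)O[Si](C)(C)C | intermediate
18 | (S)-5-bromo-8-methoxy-6-phenyl-3-(trimethylsilyloxy)-3,4-dihydronaphthalen-1(2H)-one (not isolated) | O=C1C[C@@H](O[Si](C)(C)C)Cc2c(Br)c(-c3ccccc3)cc(OC)c21 | intermediate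
19 | (S)-5-bromo-3-hydroxy-8-methoxy-6-phenyl-3,4-dihydronaphthalen-1(2H)-one | O=C1C[C@@H](O)Cc2c(Br)c(-c3ccccc3)cc(OC)c21 | intermediate
20 | (S)-5-bromo-3-(tert-butyldimethylsilyloxy)-8-methoxy-6-phenyl-3,4-dihydronaphthalen-1(2H)-one | O=C1C[C@@H](O[Si](C)(C)C(C)(C)C)Cc2c(Br)c(-c3ccccc3)cc(OC)c21 | intermediate
21 | (3S)-5-bromo-3-(tert-butyldimethylsilyloxy)-8-methoxy-6-phenyl-1,2,3,4-tetrahydronaphthalen-1-ol, both C1 epimers | OC1C[C@@H](O[Si](C)(C)C(C)(C)C)Cc2c(Br)c(-c3ccccc3)cc(OC)c21 | intermediate
22 | lithium (3S)-3-(tert-butyldimethylsilyloxy)-5-lithio-8-methoxy-6-phenyl-1,2,3,4-tetrahydronaphthalen-1-olate (not isolated) | [Li]OC1C[C@@H](O[Si](C)(C)C(C)(C)C)Cc2c([Li])c(-c3ccccc3)cc(OC)c21 | intermediate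
23 | (3S)-3-(tert-butyldimethylsilyloxy)-1-hydroxy-8-methoxy-6-phenyl-1,2,3,4-tetrahydronaphthalene-5-carbaldehyde (tetralone numbering kept), both C1 epimers | OC1C[C@@H](O[Si](C)(C)C(C)(C)C)Cc2c(C=O)c(-c3ccccc3)cc(OC)c21 | intermediate
24 | 2,2,6-trimethyl-4H-1,3-dioxin-4-one | CC1=CC(=O)OC(C)(C)O1 | starting material
25 | lithium 2,2-dimethyl-6-methylidene-6H-1,3-dioxin-4-olate (not isolated) | C=C1C=C(O[Li])OC(C)(C)O1 | intermediate
26 | 6-{2-hydroxy-2-[(3S)-3-(tert-butyldimethylsilyloxy)-1-hydroxy-8-methoxy-6-phenyl-1,2,3,4-tetrahydronaphthalen-5-yl]ethyl}-2,2-dimethyl-4H-1,3-dioxin-4-one, mixture of carbinol epimers | OC1C[C@@H](O[Si](C)(C)C(C)(C)C)Cc2c(C(O)CC3=CC(=O)OC(C)(C)O3)c(-c4ccccc4)cc(OC)c21 | intermediate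
27 | (S)-6-{2-[3-(tert-butyldimethylsilyloxy)-8-methoxy-1-oxo-6-phenyl-1,2,3,4-tetrahydronaphthalen-5-yl]-2-oxoethyl}-2,2-dimethyl-4H-1,3-dioxin-4-one | O=C1C[C@@H](O[Si](C)(C)C(C)(C)C)Cc2c(C(=O)CC3=CC(=O)OC(C)(C)O3)c(-c4ccccc4)cc(OC)c21 | intermediate
28 | (S)-5-[3-(tert-butyldimethylsilyloxy)-8-methoxy-1-oxo-6-phenyl-1,2,3,4-tetrahydronaphthalen-5-yl]-3,5-dioxopent-1-en-1-one (not isolated) | O=C1C[C@@H](O[Si](C)(C)C(C)(C)C)Cc2c(C(=O)CC(=O)C=C=O)c(-c3ccccc3)cc(OC)c21 | intermediate
29 | (S)-3-(tert-butyldimethylsilyloxy)-5-(4-hydroxy-2-oxo-2H-pyran-6-yl)-8-methoxy-6-phenyl-3,4-dihydronaphthalen-1(2H)-one | O=C1C[C@@H](O[Si](C)(C)C(C)(C)C)Cc2c(-c3cc(O)cc(=O)o3)c(-c4ccccc4)cc(OC)c21 | intermediate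
30 | (S)-3-(tert-butyldimethylsilyloxy)-8-hydroxy-5-(4-hydroxy-2-oxo-2H-pyran-6-yl)-6-phenyl-3,4-dihydronaphthalen-1(2H)-one | O=C1C[C@@H](O[Si](C)(C)C(C)(C)C)Cc2c(-c3cc(O)cc(=O)o3)c(-c4ccccc4)cc(O)c21 | intermediate
31 | wailupemycin F, (S)-3,8-dihydroxy-5-(4-hydroxy-2-oxo-2H-pyran-6-yl)-6-phenyl-3,4-dihydronaphthalen-1(2H)-one | O=C1C[C@@H](O)Cc2c1c(O)cc(-c1ccccc1)c2-c1cc(O)cc(=O)o1 | target

## Step count and least certain steps

Total step count: 17. Longest linear sequence: 17 steps (1 to 31; 2, 11 and 24 are commercial and enter in steps 1, 5 and 13).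

**Step 9 (Proposed new method).** The catalyst may discriminate the aldehyde faces poorly in the tethered transition state, or a racemic pathway carried by silyl transfer may outrun the catalysed one. Either would lower the enantiomeric purity of the only stereocentre. The fallback uses known chemistry and sets out from 17. BF3·OEt2 in CH2Cl2 at −78 °C closes ring B without chiral influence to racemic 5-bromo-3-hydroxy-8-methoxy-6-phenyl-3,4-dihydronaphthalen-1(2H)-one F1. Its antipodes are separated by preparative chromatography on a chiral stationary phase (cellulose tris(3,5-dimethylphenylcarbamate)). The S antipode is 19, where the route is rejoined at the cost of half the material.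

**Step 5 (key step).** Regioselectivity may erode, the enolate may arylate without acyl transfer, the acidic CH2 of the product may be arylated a second time, or the keto ester may condense further under the basic fluoride conditions. The fallback builds the two arms one after the other from 10 without an aryne. Ipso-desilylative Friedel–Crafts acetylation (AcCl, AlCl3, CH2Cl2, −40 °C) replaces the silyl group by acetyl and gives 2-acetyl-3-methoxy-5-phenylphenyl trifluoromethanesulfonate F2. Negishi-type coupling of F2 with the Reformatsky reagent BrZnCH2CO2Me (Pd(dba)2, P(t-Bu)3, THF) then installs the acetate arm and returns to the route at 14.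

**Step 8.** The reduction may overshoot to the primary alcohol, the silyl enol ether may hydrolyse during work-up, and the arylacetaldehyde may self-condense on standing. The fallback sets out from 16 and makes the over-reduction deliberate. i-Bu2AlH (2.5 equiv, −78 to 0 °C) gives 2-{6-bromo-3-methoxy-5-phenyl-2-[1-(trimethylsilyloxy)ethenyl]phenyl}ethanol F3. Parikh–Doering oxidation (SO3·pyridine, DMSO, i-Pr2NEt, 0 °C), basic and anhydrous, then leads to 17.

**Step 13.** Addition to the di-ortho-substituted aldehyde may be slow. Proton transfer to the basic dienolate, attack through its alpha carbon, or reversal of the addition on warming could then compete. The fallback replaces the basic enolate by Lewis-acid activation. From 24, LiN(i-Pr)2 and then Me3SiCl give trimethyl[(2,2-dimethyl-4-methylidene-4H-1,3-dioxin-6-yl)oxy]silane F4. BF3·OEt2 in CH2Cl2 at −78 °C promotes its vinylogous Mukaiyama aldol addition to 23, and an aqueous work-up that removes silyl groups from the carbinols returns to the route at 26.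

**Step 16.** The acidic hydroxypyrone may sequester the boron reagent, which would force excess reagent and higher temperature. That invites Lewis-acid-induced loss of the C3 silyloxy group and aromatisation of ring B. The fallback demethylates before the pyrone exists. From 27, BCl3 (1.5 equiv, CH2Cl2, −78 °C) gives (S)-6-{2-[3-(tert-butyldimethylsilyloxy)-8-hydroxy-1-oxo-6-phenyl-1,2,3,4-tetrahydronaphthalen-5-yl]-2-oxoethyl}-2,2-dimethyl-4H-1,3-dioxin-4-one F5. Thermolysis of F5 in toluene at 110 °C then gives 30 directly.

## Further compounds

F1 | step 9 | racemic 5-bromo-3-hydroxy-8-methoxy-6-phenyl-3,4-dihydronaphthalen-1(2H)-one | O=C1CC(O)Cc2c(Br)c(-c3ccccc3)cc(OC)c21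
F2 | step 5 | 2-acetyl-3-methoxy-5-phenylphenyl trifluoromethanesulfonate | COc1cc(-c2ccccc2)cc(OS(=O)(=O)C(F)(F)F)c1C(C)=O
F3 | step 8 | 2-{6-bromo-3-methoxy-5-phenyl-2-[1-(trimethylsilyloxy)ethenyl]phenyl}ethanol | OCCc1c(Br)c(-c2ccccc2)cc(OC)c1C(=C)O[Si](C)(C)C
F4 | step 13 | trimethyl[(2,2-dimethyl-4-methylidene-4H-1,3-dioxin-6-yl)oxy]silane | C=C1C=C(O[Si](C)(C)C)OC(C)(C)O1
F5 | step 16 | (S)-6-{2-[3-(tert-butyldimethylsilyloxy)-8-hydroxy-1-oxo-6-phenyl-1,2,3,4-tetrahydronaphthalen-5-yl]-2-oxoethyl}-2,2-dimethyl-4H-1,3-dioxin-4-one | O=C1C[C@@H](O[Si](C)(C)C(C)(C)C)Cc2c(C(=O)CC3=CC(=O)OC(C)(C)O3)c(-c4ccccc4)cc(O)c21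
A1 | alternative 1 | 2-[(2R,4S)-2,4-bis(tert-butyldimethylsilyloxy)hex-5-yn-1-yl]-3-(tert-butyldimethylsilyloxymethyl)-4-phenylfuran | CC(C)(C)[Si](C)(C)O[C@H](C#C)C[C@@H](O[Si](C)(C)C(C)(C)C)Cc1occ(-c2ccccc2)c1CO[Si](C)(C)C(C)(C)C
A2 | alternative 1 | cis-1,3-bis(tert-butyldimethylsilyloxy)-5-(tert-butyldimethylsilyloxymethyl)-6-phenyl-1,2,3,4-tetrahydronaphthalen-8-ol (target numbering) | CC(C)(C)[Si](C)(C)O[C@H]1C[C@@H](O[Si](C)(C)C(C)(C)C)Cc2c1c(O)cc(-c1ccccc1)c2CO[Si](C)(C)C(C)(C)C
A3 | alternative 2 | methyl 3-(1,3-dioxolan-2-yl)-6-methoxy-2-methyl-4-phenylbenzoate | COC(=O)c1c(OC)cc(-c2ccccc2)c(C2OCCO2)c1C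
A4 | alternative 2 | (R)-2-tert-butyl-4H-1,3-dioxin-4-one | O=C1O[C@H](C(C)(C)C)OC=C1
A5 | alternative 2 | tricyclic enol of the beta-keto lactone, ring B fused at C2–C3 to the 2-tert-butyl-1,3-dioxan-4-one, with C8 methoxy, C6 phenyl and C5 dioxolanyl | COc1cc(-c2ccccc2)c(C2OCCO2)c2c1C(O)=C1C(=O)O[C@H](C(C)(C)C)O[C@H]1C2
A6 | alternative 3 | methyl (E)-5-[4-(tert-butyldimethylsilyloxy)-2,6-dioxocyclohexyl]-5-oxo-3-phenylpent-3-enoate | COC(=O)C/C(c1ccccc1)=C\C(=O)C1C(=O)CC(O[Si](C)(C)C(C)(C)C)CC1=O
A7 | alternative 3 | methyl (S)-3-(tert-butyldimethylsilyloxy)-8-hydroxy-1-oxo-6-phenyl-1,2,3,4-tetrahydronaphthalene-5-carboxylate (target numbering) | COC(=O)c1c(-c2ccccc2)cc(O)c2c1C[C@H](O[Si](C)(C)C(C)(C)C)CC2=O
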